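The furan-2,5-dione ring is dissected into an internal alkyne (the tetrasubstituted C3=C4 unit), CO2 and CO (the C2(=O)–O1–C5(=O) unit). A zerovalent-nickel-mediated (2+2+1) annulation of (S)-nonadec-17-yn-2-yl acetate with CO2 and then CO should build the whole anhydride in one flask. It makes the bond between carbonyl C2 and C3, the ring carbon that carries the 15-acetoxyhexadecyl chain, as the ring closes. The step exploits the fact that both alkyne carbons end up acylated in the O1-bridged ring, so the direction of CO2 uptake is irrelevant. The precursor is a plain methyl-capped alkyne, reached from (S)-propylene oxide by epoxide alkynylation and an alkyne zipper.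

Key step: step 5

Remark: the acetoxy-bearing carbon is (S) (OAc > chain CH2 > CH3 > H). It is taken from (S)-2-methyloxirane, and no step breaks a bond at this center.

Step 1
Reactants: 1 hexadec-1-yne; 2 (S)-2-methyloxirane ((S)-propylene oxide)
Product: 4 (S)-nonadec-4-yn-2-ol, via hexadec-1-ynyllithium 3 (not isolated)
Conditions: 1, n-BuLi, THF, −78 °C; BF3·OEt2, then 2, −78 °C; H2O
Reagents that add atoms: none
Why: BF3-promoted epoxide alkynylation, in which the lithium acetylide 3 opens the Lewis-acid-activated oxirane by SN2 attack at the unsubstituted CH2 only, so the C–O stereocenter of 2 is carried into 4 unchanged as (S).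

Step 2
Reactants: 4 (S)-nonadec-4-yn-2-ol
Product: 6 (S)-nonadec-18-yn-2-ol, via dipotassium alkoxide acetylide salt 5 (not isolated)
Conditions: KH, H2N(CH2)3NH2, rt (gives KNH(CH2)3NH2); 4 in THF, 0 °C to rt; H2O
Reagents that add atoms: none
Why: Alkyne zipper reaction, in which the amide base relays the triple bond along the unbranched chain by repeated propargyl–allenyl prototropy until it is trapped irreversibly as the terminal acetylide in 5, while the carbinol center, held as its alkoxide, has no acidic C–H and should keep its (S) configuration.

Step 3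
Reactants: 6 (S)-nonadec-18-yn-2-ol
Product: 7 (S)-nonadec-17-yn-2-ol
Conditions: KOtBu, DMSO/THF, rt; H2O
Reagents that add atoms: none
Why: Base-mediated prototropic alkyne isomerization, in which the terminal alkyne passes through the 1,2-diene to the thermodynamically preferred methyl-capped internal alkyne under equilibrating conditions, further inward migration being much slower at room temperature.

Step 4
Reactants: 7 (S)-nonadec-17-yn-2-ol
Product: 8 (S)-nonadec-17-yn-2-yl acetate
Conditions: Ac2O, pyridine, DMAP (cat.), CH2Cl2, 0 °C to rt
Reagents that add atoms: acetic anhydride CC(=O)OC(C)=O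
Why: DMAP-catalyzed O-acylation (nucleophilic acyl transfer) of the secondary alcohol, which leaves the C–O bond of the stereocenter and the alkyne untouched.

Step 5
Reactants: 8 (S)-nonadec-17-yn-2-yl acetate
Product: 11 (S)-16-(4-methyl-2,5-dioxo-2,5-dihydrofuran-3-yl)hexadecan-2-yl acetate, via oxanickelacyclopentenone regioisomer A 9 (not isolated), via oxanickelacyclopentenone regioisomer B 10 (not isolated)
Conditions: Ni(cod)2 (1.1 equiv), TMEDA (1.2 equiv), CO2 (1 atm), THF, 0 °C to rt; then CO (1 atm), rt; 1 M HCl wash
Reagents that add atoms: carbon dioxide O=C=O; carbon monoxide [C-]#[O+]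
Why: Zerovalent nickel couples the alkyne with CO2 by oxidative cyclization to the oxanickelacyclopentenones 9 and 10; CO then inserts into the Ni–C(sp2) bond and C–O reductive elimination releases the anhydride, so the C2–C3 bond is made either in the insertion (from 9) or in the oxidative cyclization (from 10). The closest known reaction type is the stoichiometric nickel-mediated alkyne/CO2 coupling followed by carbonylation of the nickelalactone, known for simple dialkyl alkynes such as but-2-yne (giving dimethylmaleic anhydride), a formal (2+2+1) annulation. The one ring closed, the five-membered furan-2,5-dione, is completed by C–O reductive elimination from a six-membered acyl(carboxylato)nickel metallacycle after the C–C(=O) bond-forming migratory insertion. No stereocenter is created and the remote (S)-acetoxy center is not involved. The step needs only chemoselectivity for 1:1 alkyne–CO2 coupling over alkyne oligomerization or pyranone formation, which the stoichiometric nickel, the amine ligand, the low temperature and the order of the gases (CO2 first, CO second) should secure; it needs no regioselectivity, because 9 and 10 converge on the same product.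

Compound list
1 | hexadec-1-yne | CCCCCCCCCCCCCCC#C | starting material
2 | (S)-2-methyloxirane ((S)-propylene oxide) | C[C@H]1CO1 | starting material
3 | hexadec-1-ynyllithium | [Li]C#CCCCCCCCCCCCCCC | intermediate
4 | (S)-nonadec-4-yn-2-ol | C[C@H](O)CC#CCCCCCCCCCCCCCC | intermediate
5 | dipotassium salt of 6 (alkoxide at C2, acetylide at C19) | C[C@H]([O-])CCCCCCCCCCCCCCCC#[C-].[K+].[K+] | intermediate
6 | (S)-nonadec-18-yn-2-ol | C[C@H](O)CCCCCCCCCCCCCCCC#C | intermediate
7 | (S)-nonadec-17-yn-2-ol | C[C@H](O)CCCCCCCCCCCCCCC#CC | intermediate
8 | (S)-nonadec-17-yn-2-yl acetate | CC(=O)O[C@@H](C)CCCCCCCCCCCCCCC#CC | intermediate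
9 | oxanickelacyclopentenone regioisomer A: (TMEDA)Ni five-membered ring Ni–C(15-acetoxyhexadecyl)=C(CH3)–C(=O)–O, nickel on the chain-bearing carbon (N→Ni bonds written with formal charges) | CC(=O)O[C@@H](C)CCCCCCCCCCCCCCC1=C(C)C(=O)O[Ni-2]12[N+](C)(C)CC[N+]2(C)C | intermediate
10 | oxanickelacyclopentenone regioisomer B: (TMEDA)Ni five-membered ring Ni–C(CH3)=C(15-acetoxyhexadecyl)–C(=O)–O, nickel on the methyl-bearing carbon (N→Ni bonds written with formal charges) | CC(=O)O[C@@H](C)CCCCCCCCCCCCCCC1=C(C)[Ni-2]2([N+](C)(C)CC[N+]2(C)C)OC1=O | intermediate
11 | (S)-16-(4-methyl-2,5-dioxo-2,5-dihydrofuran-3-yl)hexadecan-2-yl acetate, i.e. 3-[(15S)-15-acetoxyhexadecyl]-4-methylfuran-2,5-dione | CC(=O)O[C@@H](C)CCCCCCCCCCCCCCC1=C(C)C(=O)OC1=O | target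

Total step count: 5
Longest linear sequence: 5 steps (1 and 2 to 11)

Steps most likely to fail

Step 5. On admission of CO the amine ligand may be displaced and the nickelacycle may fragment or stall at the acyl stage instead of inserting CO and eliminating the C–O bond; part of the alkyne may also be lost to nickel-mediated oligomerization. The nickel is expected to leave as volatile Ni(CO)4, which is to be swept into an iodine trap. The fallback sets out from 8, passes through 9 and 10, and comes back at 11. The nickelacycles would be protonated with 2 M HCl instead of carbonylated, giving by overall syn hydrocarboxylation the pair (2E,18S)-18-acetoxy-2-methylnonadec-2-enoic acid F1 and (S,E)-2-(15-acetoxyhexadecyl)but-2-enoic acid F2. The unseparated pair would then be closed by carboxylate-directed vinyl C–H carbonylation at divalent palladium (Pd(OAc)2, Ag2CO3, NaOAc, CO 1 atm, 1,4-dioxane, 130 °C). Both acids carry their β-hydrogen cis to CO2H, so both should converge on 11.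

Step 2. Migration over fourteen positions may stall or stay incomplete, for instance through poor solubility of the waxy C19 alkoxide in the diamine, leaving internal-alkyne isomers that cannot be separated. The fallback sets out from 2 and comes back at 8, and assembles the chain without any isomerization. Undec-10-enylmagnesium bromide F3 (from 11-bromoundec-1-ene, Mg, THF) would open 2 under CuI catalysis (THF, −30 °C; aq. NH4Cl) to (S)-tetradec-13-en-2-ol F4. Acetylation (Ac2O, pyridine, DMAP) would give (S)-tetradec-13-en-2-yl acetate F5, and hydroboration with 9-BBN-H would give (S)-14-(9-borabicyclo[3.3.1]nonan-9-yl)tetradecan-2-yl acetate F6. A B-alkyl Suzuki–Miyaura alkyl–alkyl coupling of F6 with 5-bromopent-2-yne (Pd(OAc)2, PCy3, K3PO4·H2O, THF, rt) would then give 8.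

Step 3. The prototropic equilibration may not stop cleanly at the methyl-capped alkyne: residual terminal alkyne and allene, or onward drift of the triple bond, would give isomer mixtures that the key step would carry into the anhydride. The fallback sets out from 2 and comes back at 7, and introduces the terminal methyl by C–C bond formation instead. Pentadec-1-ynyllithium F7 (from pentadec-1-yne, n-BuLi, THF, −78 °C) would open 2 (BF3·OEt2) to (S)-octadec-4-yn-2-ol F8. The zipper reaction (KNH(CH2)3NH2) would give, through the dipotassium alkoxide acetylide F9, (S)-octadec-17-yn-2-ol F10. Its dilithium alkoxide acetylide F11 (n-BuLi 2.1 equiv, THF/DMPU, −78 to 0 °C) would be methylated at carbon with MeI (1 equiv) to 7, the acetylide carbon being far more nucleophilic than the lithium alkoxide.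

Further compounds
F1 | step 5 | (2E,18S)-18-acetoxy-2-methylnonadec-2-enoic acid | CC(=O)O[C@@H](C)CCCCCCCCCCCCCC/C=C(\C)C(=O)O
F2 | step 5 | (S,E)-2-(15-acetoxyhexadecyl)but-2-enoic acid | C/C=C(\CCCCCCCCCCCCCC[C@H](C)OC(C)=O)C(=O)O
F3 | step 2 | undec-10-enylmagnesium bromide | C=CCCCCCCCCC[Mg]Br
F4 | step 2 | (S)-tetradec-13-en-2-ol | C[C@H](O)CCCCCCCCCCC=C
F5 | step 2 | (S)-tetradec-13-en-2-yl acetate | CC(=O)O[C@@H](C)CCCCCCCCCCC=C
F6 | step 2 | (S)-14-(9-borabicyclo[3.3.1]nonan-9-yl)tetradecan-2-yl acetate | CC(=O)O[C@@H](C)CCCCCCCCCCCCB1C2CCCC1CCC2
F7 | step 3 | pentadec-1-ynyllithium | [Li]C#CCCCCCCCCCCCCC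
F8 | step 3 | (S)-octadec-4-yn-2-ol | C[C@H](O)CC#CCCCCCCCCCCCCC
F9 | step 3 | dipotassium salt of F10 (alkoxide at C2, acetylide at C18) | C[C@H]([O-])CCCCCCCCCCCCCCC#[C-].[K+].[K+]
F10 | step 3 | (S)-octadec-17-yn-2-ol | C[C@H](O)CCCCCCCCCCCCCCC#C
F11 | step 3 | dilithium salt of F10 (alkoxide at C2, acetylide at C18) | C[C@H](O[Li])CCCCCCCCCCCCCCC#C[Li]
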